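## Retrosynthetic overview

1. Last bond: the C3–O ester bond, by acylation of the cis-(2S,3S) benzylic alcohol with (Z)-2-(acetoxymethyl)but-2-enoic acid; both stereocentres stay untouched.
2. Key bond: O1–C2 of the dihydrofuran, by stereoretentive palladium-catalysed closure of the ortho phenol onto a trans-vinyl epoxide. The epoxide C–O bonds come from a phenol-directed asymmetric epoxidation of an (E)-aryl diene in the same flask, which sets C2 and C3.
3. Aryl diene: Suzuki–Miyaura coupling of 5-bromo-2,4-dihydroxyacetophenone with the (E)-dienylboronate made in the flask from 2-methylbut-1-en-3-yne and pinacolborane.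
4. Acid: syn-hydroalumination of ethyl but-2-ynoate and trapping with formaldehyde (fixes the Z-alkene), then saponification and O-acetylation.
5. Rings: the benzene ring is bought; the oxirane forms first (transient), then the dihydrofuran ring; no protecting groups.

Assumption: 5-bromo-2,4-dihydroxyacetophenone is bought as a catalogue compound; the sense of induction of the bishydroxamic acid ligand, untested on phenols, is checked in a first run and the antipodal ligand is taken if needed.

## Route

Step 1
Reactants: 1 2-methylbut-1-en-3-yne; 2 pinacolborane (4,4,5,5-tetramethyl-1,3,2-dioxaborolane); 3 1-(5-bromo-2,4-dihydroxyphenyl)ethan-1-one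
Product: 5 1-{2,4-dihydroxy-5-[(1E)-3-methylbuta-1,3-dien-1-yl]phenyl}ethan-1-one, via dienyl pinacol boronate 4 (not isolated)
Conditions: 1 (1.5 equiv), 2 (1.4 equiv), Cp2Zr(H)Cl (5 mol %), Et3N (10 mol %), neat, sealed tube, 40 °C; then 3 (1.0 equiv), Pd(OAc)2 (3 mol %), SPhos (6 mol %), K3PO4 (4 equiv), dioxane–H2O 5:1, 80 °C
Reagents that add atoms: none
Why: Cp2Zr(H)Cl-catalysed hydroboration adds H–B syn and anti-Markovnikov to the terminal alkyne only, giving the (E)-dienylboronate, and Suzuki–Miyaura coupling with the unprotected ortho-bromophenol keeps that geometry, whereas a Heck reaction of isoprene with this ortho-halophenol would be diverted through a π-allyl intermediate into dihydrobenzofuran annulation; no stereocentre is formed.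

Step 2
Reactants: 5 1-{2,4-dihydroxy-5-[(1E)-3-methylbuta-1,3-dien-1-yl]phenyl}ethan-1-one
Product: 7 1-[(2S,3S)-3,6-dihydroxy-2-(prop-1-en-2-yl)-2,3-dihydro-1-benzofuran-5-yl]ethan-1-one, via trans-vinyl epoxide 6 (not isolated)
Conditions: VO(Oi-Pr)3 (5 mol %), trans-N,N′-dihydroxy-N,N′-bis(diphenylacetyl)cyclohexane-1,2-diamine (single enantiomer, 6 mol %), PhCMe2OOH (1.0 equiv), toluene, 0 °C; then Pd(PPh3)4 (5 mol %), THF, 0 °C, quench on full conversion
Reagents that add atoms: cumene hydroperoxide, CC(C)(OO)c1ccccc1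
Why: Proposed new method: a phenol-directed asymmetric epoxidation relayed in one flask into a palladium-catalysed ring closure, in which the more acidic 4-OH (para to the acetyl group) exchanges onto the chiral pentavalent vanadium bishydroxamate alkylperoxo complex, which can reach only the proximal trans-styrenyl C=C (the isopropenyl C=C is out of range) and sets both stereocentres of (2S,3S)-epoxide 6 by ligand-controlled facial selection, after which zerovalent palladium ionises the allylic C–O bond with inversion and the ortho phenoxide attacks the same carbon of the π-allyl with a second inversion (5-exo closure, faster than π–σ–π equilibration and preferred over seven-membered closure at the CH2 terminus), so C2 is retained, C3 is untouched and the cis-(2S,3S) alcohol results; the closest known reactions are the vanadium/bishydroxamic acid epoxidation of homoallylic alcohols and the Tsuji–Trost cyclisation of hydroxy vinyl epoxides with net retention.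

Step 3
Reactants: 8 ethyl but-2-ynoate; 9 diisobutylaluminium hydride (i-Bu2AlH)
Product: 11 ethyl (2Z)-2-(hydroxymethyl)but-2-enoate, via alpha-alumino enoate 10 (not isolated)
Conditions: 9 (1.3 equiv), NMO (1.3 equiv), THF, 0 °C; then CH2O (monomeric, in THF, 3 equiv), −20 °C → rt; aq. potassium sodium tartrate
Reagents that add atoms: formaldehyde, C=O
Why: The i-Bu2AlH–NMO complex hydroaluminates the ynoate syn (hydride to C3, aluminium to C2), so methyl and ester end up cis, and the alkenylalane adds to formaldehyde with retention, which fixes the (Z)-alkene of the acid part (vinylalumination, a reductive Baylis–Hillman-type aldol addition); no stereocentre is formed.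

Step 4
Reactants: 11 ethyl (2Z)-2-(hydroxymethyl)but-2-enoate
Product: 12 (2Z)-2-(hydroxymethyl)but-2-enoic acid
Conditions: LiOH·H2O (2 equiv), THF–H2O 3:1, 0 °C → rt; then 1 M HCl to pH 2
Reagents that add atoms: lithium hydroxide, [Li+].[OH-]
Why: Saponification of an ethyl ester at or below room temperature, conditions under which the trisubstituted (Z)-alkene of such hydroxymethyl enoates is not isomerised; no stereocentre is involved.

Step 5
Reactants: 12 (2Z)-2-(hydroxymethyl)but-2-enoic acid
Product: 13 (2Z)-2-[(acetyloxy)methyl]but-2-enoic acid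
Conditions: Ac2O (1.3 equiv), pyridine, CH2Cl2, 0 °C → rt; aqueous work-up at pH 2
Reagents that add atoms: acetic anhydride, CC(=O)OC(C)=O
Why: Pyridine-mediated O-acetylation of the primary allylic alcohol, with the acidic aqueous work-up returning the free carboxylic acid; the alkene geometry is not touched.

Step 6
Reactants: 13 (2Z)-2-[(acetyloxy)methyl]but-2-enoic acid; 14 2,4,6-trichlorobenzoyl chloride; 7 1-[(2S,3S)-3,6-dihydroxy-2-(prop-1-en-2-yl)-2,3-dihydro-1-benzofuran-5-yl]ethan-1-one
Product: 16 (2S,3S)-5-acetyl-6-hydroxy-2-(prop-1-en-2-yl)-2,3-dihydro-1-benzofuran-3-yl (2Z)-2-[(acetyloxy)methyl]but-2-enoate, via mixed anhydride 15 (not isolated)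
Conditions: 13 (1.5 equiv), 14 (1.5 equiv), Et3N (1.6 equiv), toluene, rt; then 7 (1.0 equiv), toluene, 70 °C
Reagents that add atoms: none
Why: Yamaguchi esterification run without a nucleophilic catalyst, the protocol used for angelates to avoid Z-to-E isomerisation, in which the secondary benzylic hydroxyl attacks the unhindered acyl carbon of the mixed anhydride while the phenol, chelated to the ortho acetyl group, stays free; only the acyl C–O bond is formed, so the (2S,3S) centres are retained.

## Compound list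

1 | 2-methylbut-1-en-3-yne | C=C(C)C#C | starting material
2 | pinacolborane (4,4,5,5-tetramethyl-1,3,2-dioxaborolane) | CC1(C)OBOC1(C)C | starting material
3 | 1-(5-bromo-2,4-dihydroxyphenyl)ethan-1-one | CC(=O)c1cc(Br)c(O)cc1O | starting material
4 | 4,4,5,5-tetramethyl-2-[(1E)-3-methylbuta-1,3-dien-1-yl]-1,3,2-dioxaborolane | C=C(C)/C=C/B1OC(C)(C)C(C)(C)O1 | intermediate
5 | 1-{2,4-dihydroxy-5-[(1E)-3-methylbuta-1,3-dien-1-yl]phenyl}ethan-1-one | CC(=O)c1cc(/C=C/C(C)=C)c(O)cc1O | intermediate
6 | 1-{2,4-dihydroxy-5-[(2S,3S)-3-(prop-1-en-2-yl)oxiran-2-yl]phenyl}ethan-1-one | C=C(C)[C@@H]1O[C@H]1c2cc(C(C)=O)c(O)cc2O | intermediate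
7 | 1-[(2S,3S)-3,6-dihydroxy-2-(prop-1-en-2-yl)-2,3-dihydro-1-benzofuran-5-yl]ethan-1-one | C=C(C)[C@@H]1Oc2cc(O)c(C(C)=O)cc2[C@@H]1O | intermediate
8 | ethyl but-2-ynoate | CC#CC(=O)OCC | starting material
9 | diisobutylaluminium hydride | CC(C)C[AlH]CC(C)C | starting material
10 | ethyl (2E)-2-[bis(2-methylpropyl)alumanyl]but-2-enoate | C/C=C(\C(=O)OCC)[Al](CC(C)C)CC(C)C | intermediate
11 | ethyl (2Z)-2-(hydroxymethyl)but-2-enoate | C/C=C(\C(=O)OCC)CO | intermediate
12 | (2Z)-2-(hydroxymethyl)but-2-enoic acid | C/C=C(\C(=O)O)CO | intermediate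
13 | (2Z)-2-[(acetyloxy)methyl]but-2-enoic acid | C/C=C(\C(=O)O)COC(C)=O | intermediate
14 | 2,4,6-trichlorobenzoyl chloride | O=C(Cl)c1c(Cl)cc(Cl)cc1Cl | starting material
15 | (2Z)-2-[(acetyloxy)methyl]but-2-enoic 2,4,6-trichlorobenzoic anhydride | C/C=C(\C(=O)OC(=O)c1c(Cl)cc(Cl)cc1Cl)COC(C)=O | intermediate
16 | (2S,3S)-5-acetyl-6-hydroxy-2-(prop-1-en-2-yl)-2,3-dihydro-1-benzofuran-3-yl (2Z)-2-[(acetyloxy)methyl]but-2-enoate | C=C(C)[C@@H]1Oc2cc(O)c(C(C)=O)cc2[C@@H]1OC(=O)/C(=C\C)COC(C)=O | target

## Step count and risks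

Total steps: 6. Longest linear sequence: 4 (steps 3, 4, 5, 6; the arene branch is steps 1, 2, 6).

**Step 2 (the proposed new step).** Three things can go wrong:
- The vanadium catalyst may be held by the salicyl ketone chelate instead of the 4-OH, which would cost direction and enantioselectivity.
- The free ortho- and para-hydroxyaryl epoxide 6 may open at the benzylic carbon before palladium is added.
- The cis:trans ratio may erode by π–σ–π isomerisation or by re-ionisation of the allyl aryl ether in 7.

Fallback with known chemistry, setting out from 5 and coming back at 7. Diene 5 is silylated on both phenols (TBSOTf, 2,6-lutidine, CH2Cl2, 0 °C) to 1-{2,4-bis[(tert-butyldimethylsilyl)oxy]-5-[(1E)-3-methylbuta-1,3-dien-1-yl]phenyl}ethan-1-one F1. Shi epoxidation follows, with the enantiomer of the fructose-derived ketone (made from L-sorbose), KHSO5 (as 2KHSO5·KHSO4·K2SO4), K2CO3, Bu4NHSO4, MeCN–dimethoxymethane–buffer pH 10.5, 0 °C. It attacks the trans-disubstituted C=C and, by analogy with trans-β-methylstyrene, gives 1-{2,4-bis[(tert-butyldimethylsilyl)oxy]-5-[(2S,3S)-3-(prop-1-en-2-yl)oxiran-2-yl]phenyl}ethan-1-one F2. Bu4NF buffered with AcOH (2.2 equiv each) is then added to F2 and Pd(PPh3)4 (5 mol %) in THF at 0 °C, so the phenol is unmasked only in the presence of the catalyst and Tsuji–Trost closure with net retention gives 7.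

**Step 3.** The alkenylalane may react poorly with monomeric formaldehyde, the ester may be over-reduced, or the Z geometry may leak through an allenolate.

Fallback setting out from 8 and coming back at 11. Pd(PPh3)4-catalysed syn-hydrostannation of 8 with Bu3SnH (THF, rt) gives ethyl (2E)-2-(tributylstannyl)but-2-enoate F3. Iododestannylation (I2, CH2Cl2, 0 °C) with retention gives ethyl (2E)-2-iodobut-2-enoate F4. Stille coupling of F4 with Bu3SnCH2OH (Pd(PPh3)4, dioxane, 80 °C) installs the hydroxymethyl group with retention and delivers 11.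

**Step 6.** The cis hydroxyl is flanked by the isopropenyl group and may acylate slowly. The acyl donor carries an electrophilic Baylis–Hillman-type allylic acetate that limits heating and excludes nucleophilic catalysts. The phenol may acylate, and the Z-alkene may isomerise.

Fallback that installs the acetate last, setting out from 11 and 7 and coming back at 16. Ester 11 is silylated (TBSCl, imidazole, DMF) to ethyl (2Z)-2-({[tert-butyl(dimethyl)silyl]oxy}methyl)but-2-enoate F5 and saponified (LiOH·H2O, THF–H2O) to (2Z)-2-({[tert-butyl(dimethyl)silyl]oxy}methyl)but-2-enoic acid F6. With 14 and Et3N, F6 gives (2Z)-2-({[tert-butyl(dimethyl)silyl]oxy}methyl)but-2-enoic 2,4,6-trichlorobenzoic anhydride F7. This donor has no allylic leaving group and tolerates the longer heating with 7 (toluene, 90 °C), giving (2S,3S)-5-acetyl-6-hydroxy-2-(prop-1-en-2-yl)-2,3-dihydro-1-benzofuran-3-yl (2Z)-2-({[tert-butyl(dimethyl)silyl]oxy}methyl)but-2-enoate F8. HF·pyridine in THF at 0 °C gives (2S,3S)-5-acetyl-6-hydroxy-2-(prop-1-en-2-yl)-2,3-dihydro-1-benzofuran-3-yl (2Z)-2-(hydroxymethyl)but-2-enoate F9. Ac2O/pyridine at 0 °C then acetylates the primary allylic hydroxyl in preference to the chelated phenol and gives 16.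

## Further compounds

F1 | step 2 | 1-{2,4-bis[(tert-butyldimethylsilyl)oxy]-5-[(1E)-3-methylbuta-1,3-dien-1-yl]phenyl}ethan-1-one | CC(=O)c1cc(/C=C/C(C)=C)c(O[Si](C)(C)C(C)(C)C)cc1O[Si](C)(C)C(C)(C)C
F2 | step 2 | 1-{2,4-bis[(tert-butyldimethylsilyl)oxy]-5-[(2S,3S)-3-(prop-1-en-2-yl)oxiran-2-yl]phenyl}ethan-1-one | C=C(C)[C@@H]1O[C@H]1c2cc(C(C)=O)c(O[Si](C)(C)C(C)(C)C)cc2O[Si](C)(C)C(C)(C)C
F3 | step 3 | ethyl (2E)-2-(tributylstannyl)but-2-enoate | C/C=C(\C(=O)OCC)[Sn](CCCC)(CCCC)CCCC
F4 | step 3 | ethyl (2E)-2-iodobut-2-enoate | C/C=C(\C(=O)OCC)I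
F5 | step 6 | ethyl (2Z)-2-({[tert-butyl(dimethyl)silyl]oxy}methyl)but-2-enoate | C/C=C(\C(=O)OCC)CO[Si](C)(C)C(C)(C)C
F6 | step 6 | (2Z)-2-({[tert-butyl(dimethyl)silyl]oxy}methyl)but-2-enoic acid | C/C=C(\C(=O)O)CO[Si](C)(C)C(C)(C)C
F7 | step 6 | (2Z)-2-({[tert-butyl(dimethyl)silyl]oxy}methyl)but-2-enoic 2,4,6-trichlorobenzoic anhydride | C/C=C(\C(=O)OC(=O)c1c(Cl)cc(Cl)cc1Cl)CO[Si](C)(C)C(C)(C)C
F8 | step 6 | (2S,3S)-5-acetyl-6-hydroxy-2-(prop-1-en-2-yl)-2,3-dihydro-1-benzofuran-3-yl (2Z)-2-({[tert-butyl(dimethyl)silyl]oxy}methyl)but-2-enoate | C=C(C)[C@@H]1Oc2cc(O)c(C(C)=O)cc2[C@@H]1OC(=O)/C(=C\C)CO[Si](C)(C)C(C)(C)C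
F9 | step 6 | (2S,3S)-5-acetyl-6-hydroxy-2-(prop-1-en-2-yl)-2,3-dihydro-1-benzofuran-3-yl (2Z)-2-(hydroxymethyl)but-2-enoate | C=C(C)[C@@H]1Oc2cc(O)c(C(C)=O)cc2[C@@H]1OC(=O)/C(=C\C)CO
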